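**Strategy.** Everything rests on disconnecting the pyranone ring (ring C) at O1–C8a. In ring A, O1 and the two methoxy oxygens sit on C8a, C5 and C7, that is ortho, ortho and para to the carbon bearing the C4 carbonyl. Ring A can therefore enter as a 2,4,6-trifluoro-3,5-dimethylphenyl ketone, and every ring A C–O bond can be made by fluoride displacement. In the key step the enolate oxygen of an acyclic 2-benzyloxy-1,3-diketone, which already carries the 2-methoxyphenyl group and the protected C3 oxygen, displaces one of two equivalent ortho fluorides. This closes ring C in one operation and leaves the C5 and C7 fluorides for methoxide.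

Key step: step 6

**Remarks on the chemistry.**
- The key-step precursor is written as its chelated enol, with the hydroxyl cis to the 2-methoxybenzoyl carbon. Because the benzyloxy oxygen outranks that carbon, this geometry is E by the CIP rules. The enol equilibrates with the diketo tautomer and both give the same enolate.
- The diketone is assembled from the fluorinated aryl ketone and 2-methoxybenzoyl chloride, which is shorter than building a fluorinated acid chloride.
- In the methoxide step the first substitution is assumed to occur at C7; the order of the two substitutions does not affect the product.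
- The target has no stereocentre.

**Route**

Step 1
Reactants: 1 1,3,5-trifluorobenzene
Product: 3 1,3,5-trifluoro-2-methylbenzene (2,4,6-trifluorotoluene), via 2,4,6-trifluorophenyllithium 2 (not isolated)
Conditions: n-BuLi (1.05 equiv), THF, −78 °C, 1 h; MeI (1.2 equiv), −78 °C to rt; fractional distillation
Reagents that add atoms: iodomethane, CI
Why: Directed ortho-lithiation followed by SN2 methylation: every ring hydrogen of 1 is flanked by two fluorines and is removed by n-BuLi at −78 °C, where aryllithium 2 does not yet lose LiF, and MeI then alkylates the C–Li bond.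

Step 2
Reactants: 3 1,3,5-trifluoro-2-methylbenzene
Product: 5 1,3,5-trifluoro-2,4-dimethylbenzene, via 2,4,6-trifluoro-3-methylphenyllithium 4 (not isolated)
Conditions: n-BuLi (1.05 equiv), THF, −78 °C, 1 h; MeI (1.2 equiv), −78 °C to rt; distillation
Reagents that add atoms: iodomethane, CI
Why: The same ortho-lithiation and SN2 methylation: the two remaining ring hydrogens of 3 are equivalent and each lies between two fluorines, so kinetic ring lithiation should outrun benzylic deprotonation and a single dimethyl compound should result.

Step 3
Reactants: 6 benzyloxyacetyl chloride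
Product: 7 2-(benzyloxy)-N-methoxy-N-methylacetamide
Conditions: MeNHOMe·HCl (1.1 equiv), Et3N (2.3 equiv), CH2Cl2, 0 °C to rt
Reagents that add atoms: N,O-dimethylhydroxylamine hydrochloride, CNOC.Cl
Why: Acylation of an amine by an acid chloride (Weinreb amide formation), with Et3N taking up both equivalents of HCl and the benzyl ether as a spectator.

Step 4
Reactants: 5 1,3,5-trifluoro-2,4-dimethylbenzene; 7 2-(benzyloxy)-N-methoxy-N-methylacetamide
Product: 10 2-(benzyloxy)-1-(2,4,6-trifluoro-3,5-dimethylphenyl)ethan-1-one, via 2,4,6-trifluoro-3,5-dimethylphenyllithium 8 (not isolated), via lithium hemiaminal chelate 9 (not isolated)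
Conditions: 5 (1.1 equiv), n-BuLi (1.05 equiv), THF, −78 °C, 1 h; 7 (1.0 equiv) in THF, −78 °C to −60 °C; 1 M HCl, −60 °C to rt
Reagents that add atoms: none
Why: Ortho-lithiation of the only ring hydrogen of 5 and Weinreb ketone synthesis: aryllithium 8 adds once to amide 7, the chelated adduct 9 persists until the acidic quench so that no tertiary alcohol can form, and keeping the mixture at or below −60 °C suppresses loss of LiF from 8.

Step 5
Reactants: 10 2-(benzyloxy)-1-(2,4,6-trifluoro-3,5-dimethylphenyl)ethan-1-one; 11 2-methoxybenzoyl chloride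
Product: 13 (E)-2-(benzyloxy)-3-hydroxy-1-(2-methoxyphenyl)-3-(2,4,6-trifluoro-3,5-dimethylphenyl)prop-2-en-1-one (chelated enol of the 1,3-diketone), via bromomagnesium enolate 12 (not isolated)
Conditions: MgBr2·OEt2 (2.5 equiv), 11 (1.2 equiv), CH2Cl2, 0 °C; i-Pr2NEt (3 equiv) added last, 0 °C to rt; 1 M HCl work-up
Reagents that add atoms: none
Why: Claisen-type C-acylation under soft enolisation: MgBr2 binds the carbonyl and benzyloxy oxygens of 10 so that i-Pr2NEt suffices to give the chelated magnesium enolate 12, whose tightly bound oxygen leaves carbon as the site that attacks the aroyl chloride, and adding the amine last keeps 10 from condensing with itself.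

Step 6
Reactants: 13 (E)-2-(benzyloxy)-3-hydroxy-1-(2-methoxyphenyl)-3-(2,4,6-trifluoro-3,5-dimethylphenyl)prop-2-en-1-one
Product: 15 3-(benzyloxy)-5,7-difluoro-2-(2-methoxyphenyl)-6,8-dimethyl-4H-chromen-4-one, via potassium enolate 14 (not isolated)
Conditions: K2CO3 (2 equiv, anhydrous), dry DMF, 60 °C, N2
Reagents that add atoms: none
Why: Intramolecular nucleophilic aromatic substitution by addition–elimination: K2CO3 converts 13 into the delocalised enolate 14, whose oxygen on the 2-methoxybenzoyl carbon adds ipso to an ortho C–F carbon (the future C8a), the negative charge of the σ-adduct is taken up at C4a by the C4 carbonyl and is further stabilised inductively by the two remaining fluorines meta to the site of attack, and fluoride is then expelled. The closest known reaction type is the carbonate-induced cyclisation of 1-(2-fluoroaryl)-1,3-diketones to flavones and chromones. Ring C closes as a six-membered ring by attack on an sp2 carbon, formally 6-endo-trig if the arene is drawn with its C4a=C8a bond conjugated to C4=O (an intramolecular oxa-Michael addition followed by loss of fluoride), which is easy because O1, C2, C3, C4 and C4a are all sp2 and can lie in one plane. No stereocentre is formed. The step needs site selectivity and chemoselectivity: the two ortho fluorines are related by the local symmetry of the aryl group and give the same chromone, the other enolate oxygen and the central carbon could only close four-membered rings, and the para fluoride is spared because the base is non-nucleophilic and no alkoxide is present before step 7.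

Step 7
Reactants: 15 3-(benzyloxy)-5,7-difluoro-2-(2-methoxyphenyl)-6,8-dimethyl-4H-chromen-4-one
Product: 17 3-(benzyloxy)-5,7-dimethoxy-2-(2-methoxyphenyl)-6,8-dimethyl-4H-chromen-4-one, via 5-fluoro-7-methoxy chromone 16 (not isolated)
Conditions: NaOMe (5 equiv), DMSO–MeOH (4:1), 70 °C; AcOH quench
Reagents that add atoms: sodium methoxide, C[O-].[Na+]
Why: Twofold nucleophilic aromatic substitution by addition–elimination: C7 is para and C5 ortho to the carbon that carries the C4 carbonyl, so both fluorides are activated, the first methoxide is expected to enter at C7 to give 16 and the second at C5, while the benzyl ether and the aryl methyl ether are inert to methoxide.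

Step 8
Reactants: 17 3-(benzyloxy)-5,7-dimethoxy-2-(2-methoxyphenyl)-6,8-dimethyl-4H-chromen-4-one
Product: 18 3-hydroxy-5,7-dimethoxy-2-(2-methoxyphenyl)-6,8-dimethyl-4H-chromen-4-one
Conditions: H2 (1 atm), 10% Pd/C (palladium metal on carbon), EtOAc–MeOH, rt
Reagents that add atoms: none
Why: Catalytic hydrogenolysis of a benzyl ether: the benzylic C–O bond is cleaved at room temperature and 1 atm, conditions under which the chromone C2=C3 bond, the carbonyl and the methyl ethers should not be reduced.

**Compound list**

1 | 1,3,5-trifluorobenzene | Fc1cc(F)cc(F)c1 | starting material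
2 | 2,4,6-trifluorophenyllithium | [Li]c1c(F)cc(F)cc1F | intermediate (not isolated)
3 | 1,3,5-trifluoro-2-methylbenzene (2,4,6-trifluorotoluene) | Cc1c(F)cc(F)cc1F | intermediate
4 | 2,4,6-trifluoro-3-methylphenyllithium | [Li]c1c(F)cc(F)c(C)c1F | intermediate (not isolated)
5 | 1,3,5-trifluoro-2,4-dimethylbenzene | Cc1c(F)cc(F)c(C)c1F | intermediate
6 | benzyloxyacetyl chloride | O=C(Cl)COCc1ccccc1 | starting material
7 | 2-(benzyloxy)-N-methoxy-N-methylacetamide | CON(C)C(=O)COCc1ccccc1 | intermediate
8 | 2,4,6-trifluoro-3,5-dimethylphenyllithium | [Li]c1c(F)c(C)c(F)c(C)c1F | intermediate (not isolated)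
9 | lithium 2-(benzyloxy)-1-[methoxy(methyl)amino]-1-(2,4,6-trifluoro-3,5-dimethylphenyl)ethan-1-olate (racemic chelate) | [Li]OC(COCc1ccccc1)(N(C)OC)c1c(F)c(C)c(F)c(C)c1F | intermediate (not isolated)
10 | 2-(benzyloxy)-1-(2,4,6-trifluoro-3,5-dimethylphenyl)ethan-1-one | O=C(COCc1ccccc1)c1c(F)c(C)c(F)c(C)c1F | intermediate
11 | 2-methoxybenzoyl chloride | COc1ccccc1C(Cl)=O | starting material
12 | bromomagnesium (Z)-2-(benzyloxy)-1-(2,4,6-trifluoro-3,5-dimethylphenyl)ethen-1-olate | Br[Mg]O/C(=C\OCc1ccccc1)c1c(F)c(C)c(F)c(C)c1F | intermediate (not isolated)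
13 | (E)-2-(benzyloxy)-3-hydroxy-1-(2-methoxyphenyl)-3-(2,4,6-trifluoro-3,5-dimethylphenyl)prop-2-en-1-one | COc1ccccc1C(=O)/C(OCc1ccccc1)=C(\O)c1c(F)c(C)c(F)c(C)c1F | intermediate
14 | potassium (E)-2-(benzyloxy)-1-(2-methoxyphenyl)-3-oxo-3-(2,4,6-trifluoro-3,5-dimethylphenyl)prop-1-en-1-olate | [K+].[O-]/C(c1ccccc1OC)=C(OCc1ccccc1)\C(=O)c1c(F)c(C)c(F)c(C)c1F | intermediate (not isolated)
15 | 3-(benzyloxy)-5,7-difluoro-2-(2-methoxyphenyl)-6,8-dimethyl-4H-chromen-4-one | COc1ccccc1-c1oc2c(C)c(F)c(C)c(F)c2c(=O)c1OCc1ccccc1 | intermediate
16 | 3-(benzyloxy)-5-fluoro-7-methoxy-2-(2-methoxyphenyl)-6,8-dimethyl-4H-chromen-4-one | COc1ccccc1-c1oc2c(C)c(OC)c(C)c(F)c2c(=O)c1OCc1ccccc1 | intermediate (not isolated)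
17 | 3-(benzyloxy)-5,7-dimethoxy-2-(2-methoxyphenyl)-6,8-dimethyl-4H-chromen-4-one | COc1ccccc1-c1oc2c(C)c(OC)c(C)c(OC)c2c(=O)c1OCc1ccccc1 | intermediate
18 | 3-hydroxy-5,7-dimethoxy-2-(2-methoxyphenyl)-6,8-dimethyl-4H-chromen-4-one | COc1ccccc1-c1oc2c(C)c(OC)c(C)c(OC)c2c(=O)c1O | target

**Totals**

Total step count: 8. Longest linear sequence: 7 steps (steps 1, 2, 4, 5, 6, 7, 8); step 3 is the only step off the main line.

**Steps most likely to fail**

Step 6 (key step). The two ortho fluorines twist the aroyl group out of the plane of the enolate, so the closure may be slow. During a long reaction the diketone may then suffer retro-Claisen cleavage by traces of hydroxide, or the para fluoride may be displaced intermolecularly. The fallback forms O1–C8a from an alkoxide, a much stronger nucleophile, at the flavanone oxidation level. It sets out from ketone 10. A lithium aldol addition (LiN(SiMe3)2, THF, −78 °C; 2-methoxybenzaldehyde; AcOH quench at −78 °C) should give 2-(benzyloxy)-3-hydroxy-3-(2-methoxyphenyl)-1-(2,4,6-trifluoro-3,5-dimethylphenyl)propan-1-one F1 as a mixture of diastereomers. With Cs2CO3 in DMF at room temperature the secondary alkoxide of this aldol should displace an ortho fluoride; retro-aldol only returns 10 and the aldehyde, which recombine, whereas the substitution is irreversible. This should give 3-(benzyloxy)-5,7-difluoro-2-(2-methoxyphenyl)-6,8-dimethylchroman-4-one F2. Dehydrogenation of this flavanone with DDQ in 1,4-dioxane at reflux erases both stereocentres and comes back to the route at 15.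

Step 7. The second substitution may stall, because the first methoxy group weakens the activation by the C4 carbonyl and the remaining fluoride is flanked on both sides. Prolonged exposure to methoxide may also open the pyranone by addition at C2. The fallback sets out from 15. The methoxide exchange is stopped after one substitution (NaOMe, 1.05 equiv, THF–MeOH, 0 °C to rt) and 16 is isolated. The C5 fluoride is then replaced under weakly basic conditions by an α-effect oxygen nucleophile, (E)-benzaldehyde oxime with Cs2CO3 in DMSO at 80 °C. This should give (E)-benzaldehyde O-[3-(benzyloxy)-7-methoxy-2-(2-methoxyphenyl)-6,8-dimethyl-4-oxo-4H-chromen-5-yl]oxime F3, which is not isolated and fragments in the flask to benzonitrile and the phenoxide. Work-up should give 3-(benzyloxy)-5-hydroxy-7-methoxy-2-(2-methoxyphenyl)-6,8-dimethyl-4H-chromen-4-one F4. O-Methylation of this chelated phenol (MeI, K2CO3, DMF, 50 °C) comes back to the route at 17.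

Step 5. Acylation may take place at the enolate oxygen instead of carbon, or the enolate of 10, stabilised by the electron-poor aryl group, may react too slowly. The fallback exchanges the roles of the two fragments, so that the more nucleophilic enolate of an electron-rich aryl ketone meets a more electrophilic fluorinated aroyl chloride. It sets out from 5 and 7. Arene 5 is lithiated as in step 4 and aryllithium 8 is quenched with CO2 (THF, −78 °C; HCl work-up) to give 2,4,6-trifluoro-3,5-dimethylbenzoic acid F5. (COCl)2 and catalytic DMF in CH2Cl2 convert it into 2,4,6-trifluoro-3,5-dimethylbenzoyl chloride F6. Separately, Weinreb amide 7 and commercial 2-methoxyphenylmagnesium bromide (THF, 0 °C; HCl work-up) give 2-(benzyloxy)-1-(2-methoxyphenyl)ethan-1-one F7. This ketone is enolised with LiN(SiMe3)2 (2.2 equiv, THF, −78 °C) and C-acylated with the acid chloride F6, a pairing of α-alkoxy aryl ketone enolate and aroyl chloride that is well established in flavonol synthesis. The fallback comes back to the route at 13.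

**Further compounds**

F1 | step 6 | 2-(benzyloxy)-3-hydroxy-3-(2-methoxyphenyl)-1-(2,4,6-trifluoro-3,5-dimethylphenyl)propan-1-one (mixture of racemic diastereomers) | COc1ccccc1C(O)C(OCc1ccccc1)C(=O)c1c(F)c(C)c(F)c(C)c1F
F2 | step 6 | 3-(benzyloxy)-5,7-difluoro-2-(2-methoxyphenyl)-6,8-dimethylchroman-4-one (mixture of racemic diastereomers) | COc1ccccc1C1Oc2c(C)c(F)c(C)c(F)c2C(=O)C1OCc1ccccc1
F3 | step 7 | (E)-benzaldehyde O-[3-(benzyloxy)-7-methoxy-2-(2-methoxyphenyl)-6,8-dimethyl-4-oxo-4H-chromen-5-yl]oxime | COc1ccccc1-c1oc2c(C)c(OC)c(C)c(O/N=C/c3ccccc3)c2c(=O)c1OCc1ccccc1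
F4 | step 7 | 3-(benzyloxy)-5-hydroxy-7-methoxy-2-(2-methoxyphenyl)-6,8-dimethyl-4H-chromen-4-one | COc1ccccc1-c1oc2c(C)c(OC)c(C)c(O)c2c(=O)c1OCc1ccccc1
F5 | step 5 | 2,4,6-trifluoro-3,5-dimethylbenzoic acid | OC(=O)c1c(F)c(C)c(F)c(C)c1F
F6 | step 5 | 2,4,6-trifluoro-3,5-dimethylbenzoyl chloride | O=C(Cl)c1c(F)c(C)c(F)c(C)c1F
F7 | step 5 | 2-(benzyloxy)-1-(2-methoxyphenyl)ethan-1-one | COc1ccccc1C(=O)COCc1ccccc1
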